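**Retrosynthetic overview**
- The (E)-3-methyl-2-enoic acid is made last from a terminal alkyne by syn-methylalumination and carboxylation.
- The C3 methylene comes from a 3β-alcohol (oxidation, hydrazone reduction); the 8,9-olefin comes from acid convergence of the ring B olefin isomers.
- Both rings form in one cationic cascade from an acyclic (S,S)-epoxide: ring A first (C4–C5 bond), then ring B (C9–C10 bond).
- The epoxide substrate comes from an epoxy alcohol and prenyl Grignard (via the triflate); the epoxy alcohol comes from the terminal isopropylidene group by C–H hydroxylation and asymmetric epoxidation, whose C–O bonds carry all the stereochemical information.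
- The acyclic enyne comes from farnesyl bromide and propargyl bromide.

Assumption: (2E,6E)-farnesyl bromide and prenylmagnesium chloride solution are bought as such; ring positions in the explanations use labdane-style numbering (C3 carbinol carbon, C4 quaternary carbon bearing the methylpentenyl chain, C5/C10 ring fusion, C8/C9 ring B olefin).

Step 1
Reactants: 1 (2E,6E)-farnesyl bromide; 2 propargyl bromide
Product: 3 (5E,9E)-6,10,14-trimethylpentadeca-5,9,13-trien-1-yne
Conditions: 2 (1.3 equiv), n-BuLi (2.6 equiv), TMEDA, Et2O/hexane, −78 °C; then 1, −78 → 0 °C; H2O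
Reagents that add atoms: none
Why: SN2 propargylation, in which the sp3 carbon of 1,3-dilithiopropyne (made in the flask from 2 and n-BuLi) displaces the primary allylic bromide without allylic transposition, leaving both E-olefins untouched and forming no stereocentre.

Step 2
Reactants: 3 (5E,9E)-6,10,14-trimethylpentadeca-5,9,13-trien-1-yne
Product: 5 [(2S,3S)-3-[(3E,7E)-3,7-dimethyldodeca-3,7-dien-11-yn-1-yl]-2-methyloxiran-2-yl]methanol, via allylic alcohol 4 (not isolated)
Conditions: SeO2 (0.2 equiv), t-BuOOH (3.5 equiv, anhydrous, decane), CH2Cl2, 10 °C; then 4 Å MS, Ti(OiPr)4 (1.0 equiv), L-(+)-DET (1.2 equiv), −25 °C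
Reagents that add atoms: tert-butyl hydroperoxide, CC(C)(C)OO
Why: Proposed new method: a one-flask selenium/titanium relay in which SeO2-catalysed ene reaction and [2,3]-sigmatropic shift hydroxylate only the (E)-methyl group of the terminal isopropylidene unit (Riley-type allylic oxidation), and the allylic alcohol 4, the only substrate the tetravalent titanium tartrate can bind, is then epoxidised in the same flask by the same hydroperoxide charge (Katsuki–Sharpless asymmetric epoxidation), L-(+)-diethyl tartrate directing oxygen to the olefin face that gives the (2S,3S)-epoxide and thereby fixing the future C4 and C3 centres; site selectivity comes from selenium, enantioselectivity from titanium, excess titanium alkoxide scavenges selenium oxo-acids, and the closest known reaction type is the one-pot ene-hydroperoxidation/Ti(OiPr)4 oxygen-transfer route to epoxy alcohols.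

Step 3
Reactants: 5 [(2S,3S)-3-[(3E,7E)-3,7-dimethyldodeca-3,7-dien-11-yn-1-yl]-2-methyloxiran-2-yl]methanol; 6 prenylmagnesium chloride (3-methylbut-2-en-1-ylmagnesium chloride)
Product: 8 (2S,3S)-3-[(3E,7E)-3,7-dimethyldodeca-3,7-dien-11-yn-1-yl]-2-methyl-2-(4-methylpent-3-en-1-yl)oxirane, via epoxy triflate 7 (not isolated)
Conditions: Tf2O, 2,6-lutidine, CH2Cl2, −78 °C; then 6 (3.5 equiv), CuBr·SMe2 (10 mol%), THF, −78 → −40 °C
Reagents that add atoms: none
Why: Copper-catalysed sp3–sp3 coupling of a primary triflate and an allylic Grignard reagent, which bonds at its unsubstituted CH2 terminus and displaces the oxiranylmethyl triflate far faster than the trisubstituted epoxide can open, so both epoxide stereocentres are carried over unchanged (one extra equivalent of Grignard is consumed by the alkyne C–H, which is restored on work-up).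

Step 4
Reactants: 8 (2S,3S)-3-[(3E,7E)-3,7-dimethyldodeca-3,7-dien-11-yn-1-yl]-2-methyl-2-(4-methylpent-3-en-1-yl)oxirane
Product: 9 (1S,2S,4aR,5S,8aR)-5-(but-3-yn-1-yl)-1,4a-dimethyl-6-methylidene-1-(4-methylpent-3-en-1-yl)decahydronaphthalen-2-ol (drawn component of a ring B olefin-isomer mixture)
Conditions: MeAlCl2 (1.5 equiv), CH2Cl2, −78 °C; Et3N, then aq. NaHCO3
Reagents that add atoms: none
Why: Epoxide-initiated cation–olefin bicyclisation through a chair–chair transition state, in which the proximal E-olefin attacks the tertiary epoxide carbon with inversion (C4: methyl axial β, methylpentenyl chain equatorial α), the retained C–O bond becomes the equatorial 3β-hydroxyl, and anti addition across the two E-olefins closes ring A and then ring B trans-fused (5α-H, 10β-methyl); the C8 cation loses a proton unselectively, so the exocyclic, 7,8- and 8,9-olefins form together and are converged in step 5, while the terminal alkyne and the side-chain olefin cannot reach a stabilised cation.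

Step 5
Reactants: 9 (ring B olefin-isomer mixture)
Product: 10 (1S,2S,4aS,8aR)-5-(but-3-yn-1-yl)-1,4a,6-trimethyl-1-(4-methylpent-3-en-1-yl)-1,2,3,4,4a,7,8,8a-octahydronaphthalen-2-ol
Conditions: TsOH·H2O (0.2 equiv), benzene, 60 °C
Reagents that add atoms: none
Why: Acid-catalysed olefin isomerisation, in which reversible protonation of the exocyclic and trisubstituted ring olefins regenerates the same tertiary C8 cation and loss of the axial C9 proton funnels the mixture to the thermodynamically preferred tetrasubstituted 8,9-olefin; the acyclic trisubstituted olefin is already at its thermodynamic position and C3, C4, C5 and C10 are untouched.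

Step 6
Reactants: 10 (1S,2S,4aS,8aR)-5-(but-3-yn-1-yl)-1,4a,6-trimethyl-1-(4-methylpent-3-en-1-yl)-1,2,3,4,4a,7,8,8a-octahydronaphthalen-2-ol
Product: 11 (1S,4aS,8aR)-5-(but-3-yn-1-yl)-1,4a,6-trimethyl-1-(4-methylpent-3-en-1-yl)-3,4,4a,7,8,8a-hexahydronaphthalen-2(1H)-one
Conditions: Dess–Martin periodinane, CH2Cl2, 0 → 20 °C
Reagents that add atoms: none
Why: Dess–Martin oxidation of the hindered secondary alcohol under neutral conditions; the neighbouring C4 is quaternary, so no stereocentre can epimerise.

Step 7
Reactants: 11 (1S,4aS,8aR)-5-(but-3-yn-1-yl)-1,4a,6-trimethyl-1-(4-methylpent-3-en-1-yl)-3,4,4a,7,8,8a-hexahydronaphthalen-2(1H)-one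
Product: 13 (4aS,5S,8aS)-1-(but-3-yn-1-yl)-2,5,8a-trimethyl-5-(4-methylpent-3-en-1-yl)-3,4,4a,5,6,7,8,8a-octahydronaphthalene, via tosylhydrazone 12 (not isolated)
Conditions: TsNHNH2, EtOH, 75 °C; then catecholborane, CHCl3, 0 °C; NaOAc·3H2O, 60 °C
Reagents that add atoms: none
Why: Caglioti-type tosylhydrazone reduction (Kabalka variant), in which hydride adds to the C=N bond, acetate triggers loss of sulfinate and the alkyldiazene extrudes N2 to leave CH2 at C3 under conditions too mild to isomerise the terminal alkyne or move the olefins; C4, C5 and C10 are unaffected.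

Step 8
Reactants: 13 (4aS,5S,8aS)-1-(but-3-yn-1-yl)-2,5,8a-trimethyl-5-(4-methylpent-3-en-1-yl)-3,4,4a,5,6,7,8,8a-octahydronaphthalene
Product: 15 (2E)-3-methyl-5-[(4aS,5S,8aS)-2,5,8a-trimethyl-5-(4-methylpent-3-en-1-yl)-3,4,4a,5,6,7,8,8a-octahydronaphthalen-1-yl]pent-2-enoic acid (CNP0237483.2), via alkenylalane 14 (not isolated)
Conditions: Me3Al (2.5 equiv), Cp2ZrCl2 (0.2 equiv), CH2Cl2, 20 °C; then n-BuLi, THF, −78 °C; CO2, −78 → 20 °C; 1 M HCl
Reagents that add atoms: trimethylaluminium, C[Al](C)C; carbon dioxide, O=C=O
Why: Negishi zirconium-catalysed syn-methylalumination of the terminal alkyne puts methyl on the internal carbon and aluminium on the terminus, and carboxylation of the derived alanate with retention gives the (E)-3-methyl-2-enoic acid directly; the tri- and tetrasubstituted olefins are inert and no stereocentre is touched.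

**Compound list**
1 | (2E,6E)-farnesyl bromide [(2E,6E)-1-bromo-3,7,11-trimethyldodeca-2,6,10-triene] | CC(C)=CCC/C(C)=C/CC/C(C)=C/CBr | starting material
2 | propargyl bromide (3-bromoprop-1-yne) | C#CCBr | starting material
3 | (5E,9E)-6,10,14-trimethylpentadeca-5,9,13-trien-1-yne | CC(C)=CCC/C(C)=C/CC/C(C)=C/CCC#C | intermediate
4 | (2E,6E,10E)-2,6,10-trimethylpentadeca-2,6,10-trien-14-yn-1-ol (allylic alcohol, not isolated) | OC/C(C)=C/CC/C(C)=C/CC/C(C)=C/CCC#C | intermediate
5 | [(2S,3S)-3-[(3E,7E)-3,7-dimethyldodeca-3,7-dien-11-yn-1-yl]-2-methyloxiran-2-yl]methanol | OC[C@]1(C)O[C@H]1CC/C(C)=C/CC/C(C)=C/CCC#C | intermediate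
6 | prenylmagnesium chloride (3-methylbut-2-en-1-ylmagnesium chloride) | CC(C)=CC[Mg]Cl | starting material
7 | [(2S,3S)-3-[(3E,7E)-3,7-dimethyldodeca-3,7-dien-11-yn-1-yl]-2-methyloxiran-2-yl]methyl trifluoromethanesulfonate (epoxy triflate, not isolated) | O=S(=O)(OC[C@]1(C)O[C@H]1CC/C(C)=C/CC/C(C)=C/CCC#C)C(F)(F)F | intermediate
8 | (2S,3S)-3-[(3E,7E)-3,7-dimethyldodeca-3,7-dien-11-yn-1-yl]-2-methyl-2-(4-methylpent-3-en-1-yl)oxirane | CC(C)=CCC[C@]1(C)O[C@H]1CC/C(C)=C/CC/C(C)=C/CCC#C | intermediate
9 | (1S,2S,4aR,5S,8aR)-5-(but-3-yn-1-yl)-1,4a-dimethyl-6-methylidene-1-(4-methylpent-3-en-1-yl)decahydronaphthalen-2-ol (exocyclic isomer drawn; formed together with its endocyclic 6,7- and 5,6-olefin isomers) | CC(C)=CCC[C@]1(C)[C@@H](O)CC[C@]2(C)[C@@H](CCC#C)C(=C)CC[C@@H]12 | intermediate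
10 | (1S,2S,4aS,8aR)-5-(but-3-yn-1-yl)-1,4a,6-trimethyl-1-(4-methylpent-3-en-1-yl)-1,2,3,4,4a,7,8,8a-octahydronaphthalen-2-ol | CC(C)=CCC[C@]1(C)[C@@H](O)CC[C@]2(C)C(CCC#C)=C(C)CC[C@@H]12 | intermediate
11 | (1S,4aS,8aR)-5-(but-3-yn-1-yl)-1,4a,6-trimethyl-1-(4-methylpent-3-en-1-yl)-3,4,4a,7,8,8a-hexahydronaphthalen-2(1H)-one | CC(C)=CCC[C@]1(C)C(=O)CC[C@]2(C)C(CCC#C)=C(C)CC[C@@H]12 | intermediate
12 | 4-methyl-N'-[(1S,4aS,8aR)-5-(but-3-yn-1-yl)-1,4a,6-trimethyl-1-(4-methylpent-3-en-1-yl)-3,4,4a,7,8,8a-hexahydronaphthalen-2(1H)-ylidene]benzenesulfonohydrazide (tosylhydrazone, C=N geometry not assigned, not isolated) | CC(C)=CCC[C@]1(C)C(=NNS(=O)(=O)c3ccc(C)cc3)CC[C@]2(C)C(CCC#C)=C(C)CC[C@@H]12 | intermediate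
13 | (4aS,5S,8aS)-1-(but-3-yn-1-yl)-2,5,8a-trimethyl-5-(4-methylpent-3-en-1-yl)-3,4,4a,5,6,7,8,8a-octahydronaphthalene | CC(C)=CCC[C@]1(C)CCC[C@]2(C)C(CCC#C)=C(C)CC[C@@H]12 | intermediate
14 | dimethyl[(1E)-2-methyl-4-[(4aS,5S,8aS)-2,5,8a-trimethyl-5-(4-methylpent-3-en-1-yl)-3,4,4a,5,6,7,8,8a-octahydronaphthalen-1-yl]but-1-en-1-yl]alumane (alkenylalane, not isolated) | CC(C)=CCC[C@]1(C)CCC[C@]2(C)C(CC/C(C)=C/[Al](C)C)=C(C)CC[C@@H]12 | intermediate
15 | (2E)-3-methyl-5-[(4aS,5S,8aS)-2,5,8a-trimethyl-5-(4-methylpent-3-en-1-yl)-3,4,4a,5,6,7,8,8a-octahydronaphthalen-1-yl]pent-2-enoic acid (CNP0237483.2) | CC(C)=CCC[C@]1(C)CCC[C@]2(C)C(CC/C(C)=C/C(=O)O)=C(C)CC[C@@H]12 | target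

**Totals**
Total step count: 8. Longest linear sequence: 8 steps (from 1).

**Steps most likely to fail**

Step 2 (the proposed relay). Selenium residues may poison or racemise the titanium tartrate epoxidation, or the epoxy alcohol may not survive the selenium oxo-acids. The fallback uses known chemistry, sets out from 3 and comes back at 5. The relay is abandoned for the classical two-operation sequence: SeO2 (0.5 equiv), t-BuOOH and salicylic acid (cat.) in CH2Cl2 at 20 °C, chromatographic isolation of allylic alcohol 4 free of selenium (unreacted 3 recycled), then catalytic Katsuki–Sharpless epoxidation with Ti(OiPr)4 (10 mol%), L-(+)-DET (12 mol%), t-BuOOH and 4 Å MS at −20 °C. This fallback makes no compound outside the list (F0).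

Step 4 (cationic bicyclisation). The cascade may stop after ring A or divert to epoxide rearrangement, giving a low yield of bicycle. The fallback sets out from 8 and comes back at 9 and changes the manifold from cationic to radical. Cp2TiCl, generated from Cp2TiCl2 (2.2 equiv) and Mn dust in THF at 20 °C, opens the epoxide homolytically at the tertiary carbon with trivalent titanium, keeping the C3–O bond and its S configuration. Two 6-endo radical closures follow, and β-hydride elimination from the C8–titanium species gives only the exocyclic olefin form of 9. In this variant C4 is set by the chair transition state (larger chain equatorial) instead of by inversion, so a minor 4-epimer must be removed by chromatography before step 5. This fallback makes no compound outside the list (F0).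

Step 7 (C3 deoxygenation). Hydrazone formation at the neopentyl ketone may be slow. If the diazene fragments through a free C3 radical, that radical can close 5-exo onto the side-chain olefin. The fallback sets out from 10 and comes back at 13, bypassing 11 and 12. Alcohol 10 is converted with n-BuLi and ClP(O)(NMe2)2 in THF/TMEDA into (1S,2S,4aS,8aR)-5-(but-3-yn-1-yl)-1,4a,6-trimethyl-1-(4-methylpent-3-en-1-yl)-1,2,3,4,4a,7,8,8a-octahydronaphthalen-2-yl N,N,N',N'-tetramethylphosphorodiamidate F1. The C3–O bond of F1 is then cleaved with Li in EtNH2/t-BuOH/THF at 0 °C (Ireland deoxygenation). Under these conditions the alkyne is protected as its lithium acetylide, and electron transfer turns the transient C3 radical into the carbanion faster than it can cyclise.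

**Further compounds**
F0 | step 2 | none | none
F0 | step 4 | none | none
F1 | step 7 | (1S,2S,4aS,8aR)-5-(but-3-yn-1-yl)-1,4a,6-trimethyl-1-(4-methylpent-3-en-1-yl)-1,2,3,4,4a,7,8,8a-octahydronaphthalen-2-yl N,N,N',N'-tetramethylphosphorodiamidate | CC(C)=CCC[C@]1(C)[C@@H](OP(=O)(N(C)C)N(C)C)CC[C@]2(C)C(CCC#C)=C(C)CC[C@@H]12
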